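**Retrosynthetic overview**

1. The aldehyde is released last from a dioxolane, and the indenone C1=O is made just before that by autoxidation of the indene C1H2, so both carbonyl groups stay masked while the azulene is built.
2. Key disconnection: the seven-membered ring of the azulene, at Az8–Az8a and Az3a–Az4. The strategy rests on this feature: Az4(CH3)–Az5–Az6–Az7(isopropyl)–Az8 carry the substitution pattern of C2–C6 of a 2-methyl-5-isopropylpyridine, and the five-membered ring Az1(CH3)/Az2/Az3(indenyl)/Az3a/Az8a is a 1,3-disubstituted cyclopentadiene. The partners are therefore an N-butylpyridinium salt and an indenylcyclopentadienide (Ziegler–Hafner).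
3. The cyclopentadiene comes from 1,2-addition of a 2-indenyl Grignard reagent to 3-methylcyclopent-2-enone and dehydration, which fixes the 1,3-pattern without ambiguity.
4. The 2-bromoindene comes from 4-bromo-3,7-dimethylindan-1-one (formylation, acetal, alpha-bromination, reduction, dehydration), itself from 4-bromotoluene and crotonyl chloride. The pyridinium salt comes from 5-bromo-2-methylpyridine (Negishi isopropylation, N-butylation).
5. Ring order: indanone five-membered ring (step 1); the cyclopentadiene ring is bought as the cyclopentenone; azulene seven-membered ring (step 10).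

Key step: step 10

Assumption: the 1H-indene intermediates are drawn as the 3-methyl (C1H2) tautomer expected at base equilibrium, the 1-methyl tautomer gives the same indenyl anion so the route does not depend on this, and the sp3 stereocentres of the indanone stage are carried as racemic or diastereomeric mixtures and are all removed before the target, which has none.

**Route**

Step 1
Reactants: 1 4-bromotoluene; 2 (E)-but-2-enoyl chloride (crotonyl chloride)
Product: 4 4-bromo-3,7-dimethyl-2,3-dihydro-1H-inden-1-one (racemic), via aryl propenyl ketone 3 (not isolated)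
Conditions: AlCl3, CH2Cl2, 0 °C to rt; solvent removed; conc. H2SO4, 85 °C
Reagents that add atoms: none
Why: Friedel–Crafts acylation goes ortho to the methyl group (para is blocked by bromine) to give 3, and the acid-mediated Nazarov-type cyclisation can only close onto the single free position ortho to the acyl group, which places bromine at C4 and methyl at C7 of the 3-methylindanone.

Step 2
Reactants: 4 4-bromo-3,7-dimethyl-2,3-dihydro-1H-inden-1-one
Product: 5 3,7-dimethyl-1-oxo-2,3-dihydro-1H-indene-4-carbaldehyde (racemic)
Conditions: Pd(OAc)2 (cat.), di(1-adamantyl)-n-butylphosphine (cat.), TMEDA, CO/H2 (1:1, 5 bar), toluene, 100 °C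
Reagents that add atoms: carbon monoxide, [C-]#[O+]
Why: Palladium-catalysed reductive carbonylation (formylation) of an aryl bromide with synthesis gas, under which the aryl ketone is inert and TMEDA takes up the HBr.

Step 3
Reactants: 5 3,7-dimethyl-1-oxo-2,3-dihydro-1H-indene-4-carbaldehyde
Product: 6 4-(1,3-dioxolan-2-yl)-3,7-dimethyl-2,3-dihydro-1H-inden-1-one (racemic)
Conditions: ethylene glycol (1.2 equiv), PPTS (cat.), benzene, reflux, Dean–Stark
Reagents that add atoms: ethylene glycol, OCCO
Why: Acid-catalysed acetalisation with azeotropic removal of water is much faster at the aryl aldehyde than at the conjugated, peri-hindered indanone carbonyl, so a small excess of diol should protect the aldehyde alone.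

Step 4
Reactants: 6 4-(1,3-dioxolan-2-yl)-3,7-dimethyl-2,3-dihydro-1H-inden-1-one
Product: 8 2-bromo-4-(1,3-dioxolan-2-yl)-3,7-dimethyl-2,3-dihydro-1H-inden-1-one (diastereomer mixture), via silyl enol ether 7 (not isolated)
Conditions: LiN(SiMe3)2, Me3SiCl, THF, –78 °C; then NBS, THF, –78 to 0 °C
Reagents that add atoms: N-bromosuccinimide, O=C1CCC(=O)N1Br; chlorotrimethylsilane, C[Si](C)(C)Cl (silyl group in intermediate 7 only)
Why: The ketone can enolise only towards C2, and bromination of the silyl enol ether with NBS is a neutral alpha-bromination that spares the dioxolane.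

Step 5
Reactants: 8 2-bromo-4-(1,3-dioxolan-2-yl)-3,7-dimethyl-2,3-dihydro-1H-inden-1-one
Product: 9 2-bromo-4-(1,3-dioxolan-2-yl)-3,7-dimethyl-2,3-dihydro-1H-inden-1-ol (diastereomer mixture)
Conditions: NaBH4, MeOH/THF, 0 °C
Reagents that add atoms: none
Why: Borohydride reduction of the alpha-bromo ketone at low temperature should give the bromohydrin before epoxide closure competes, and the configuration of the new carbinol does not matter because it is lost in step 6.

Step 6
Reactants: 9 2-bromo-4-(1,3-dioxolan-2-yl)-3,7-dimethyl-2,3-dihydro-1H-inden-1-ol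
Product: 11 2-(2-bromo-3,7-dimethyl-1H-inden-4-yl)-1,3-dioxolane, via 1-methyl tautomer 10 (not isolated)
Conditions: TsOH·H2O (cat.), toluene, reflux, Dean–Stark; then Et3N, 40 °C
Reagents that add atoms: none
Why: Acid-catalysed E1 dehydration of the benzylic alcohol under water-removing conditions that keep the dioxolane intact gives the 2-bromoindene 10, and the amine-catalysed 1,3-proton shift typical of 1-alkylindenes should then move the double bond to the more substituted C2=C3 position.

Step 7
Reactants: 11 2-(2-bromo-3,7-dimethyl-1H-inden-4-yl)-1,3-dioxolane; 12 3-methylcyclopent-2-en-1-one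
Product: 15 2-[3,7-dimethyl-2-(4-methylcyclopenta-1,3-dien-1-yl)-1H-inden-4-yl]-1,3-dioxolane (one cyclopentadiene tautomer drawn), via indenylmagnesium bromide 13 (not isolated), via cyclopentenol 14 (not isolated)
Conditions: Mg turnings (I2-activated), THF, reflux; then LaCl3·2LiCl, 12, THF, –20 to 0 °C; aq. NH4Cl; then PPTS (cat.), MgSO4, CH2Cl2, 0 °C to rt
Reagents that add atoms: magnesium, [Mg] (in intermediate 13 only; none in 15)
Why: Magnesium insertion into the vinylic C–Br bond gives the 2-indenyl Grignard reagent as it does for 2-bromoindene itself, LaCl3·2LiCl favours 1,2-addition to the enone over enolisation, and the doubly allylic tertiary alcohol 14 loses water under trace acid to the cyclopentadiene, in which addition at C1 of a 3-methylcyclopentenone guarantees the 1,3-relationship of methyl and indenyl groups.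

Step 8
Reactants: 16 5-bromo-2-methylpyridine
Product: 17 5-isopropyl-2-methylpyridine
Conditions: iPrZnBr, Pd(OAc)2 (cat.), CPhos (cat.), THF/toluene, rt
Reagents that add atoms: isopropylzinc bromide, CC(C)[Zn]Br
Why: Negishi coupling of a secondary alkylzinc halide with a heteroaryl bromide, in which the CPhos ligand speeds reductive elimination relative to beta-hydride elimination so that the isopropyl group should be transferred without isomerisation to n-propyl.

Step 9
Reactants: 17 5-isopropyl-2-methylpyridine; 18 1-bromobutane
Product: 19 1-butyl-5-isopropyl-2-methylpyridinium bromide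
Conditions: 1-bromobutane (excess), MeCN, reflux
Reagents that add atoms: none
Why: Menshutkin N-alkylation of the pyridine nitrogen with a primary bromide, which the 2-methyl group slows but does not prevent.

Step 10
Reactants: 15 2-[3,7-dimethyl-2-(4-methylcyclopenta-1,3-dien-1-yl)-1H-inden-4-yl]-1,3-dioxolane; 19 1-butyl-5-isopropyl-2-methylpyridinium bromide
Product: 24 2-[2-(guaiazulen-3-yl)-3,7-dimethyl-1H-inden-4-yl]-1,3-dioxolane, via sodium cyclopentadienide 20 (not isolated), via dihydropyridine 21 (not isolated), via aminodienyl fulvene 22 (not isolated), via aminodihydroazulene 23 (not isolated)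
Conditions: NaH (1.0 equiv), THF, 0 °C; 19, pyridine, 0 °C to rt; then triethanolamine, THF distilled off, 170 °C
Reagents that add atoms: sodium hydride, [Na+].[H-] (sodium in intermediate 20 only; none in 24)
Why: Ziegler–Hafner azulene synthesis in its N-alkylpyridinium form: cyclopentadienide 20 attacks C6 of 19, the unsubstituted alpha carbon, through the ring CH next to its methyl group (bond Az8–Az8a) to give dihydropyridine 21, whose N–C6 bond opens in a six-electron electrocyclic step and, after proton shifts, leaves the vinylogous 6-aminofulvene 22 with the butylamino group on the methyl-bearing carbon that becomes Az4. On heating, 22 should undergo the thermally allowed ten-electron electrocyclisation between the fulvene ring CH next to the indenyl group and this enamine carbon (bond Az3a–Az4), which closes the seven-membered ring as aminodihydroazulene 23, and loss of butylamine then aromatises the azulene. The closest known reaction type is the preparation of azulenes from sodium cyclopentadienides and N-alkylpyridinium salts, for which alkyl-substituted partners on both sides have been used. No stereocentre is created in 24, the sp3 centres of 21 and 23 being transient. The step needs attack at the cyclopentadienide CH flanked by the methyl group instead of the one flanked by the bulky, twisted indenyl group, and at C6 instead of the methyl-blocked C2 of the pyridinium ring; both are the less hindered choices, the addition stays reversible until the ring opens, and once the side chain sits beside the methyl group the only ring CH left for closure is the one beside the indenyl group. One equivalent of NaH removes only the cyclopentadiene proton, the most acidic in 15, so that the indene CH2 and the dioxolane pass through unchanged.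

Step 11
Reactants: 24 2-[2-(guaiazulen-3-yl)-3,7-dimethyl-1H-inden-4-yl]-1,3-dioxolane
Product: 26 4-(1,3-dioxolan-2-yl)-2-(guaiazulen-3-yl)-3,7-dimethyl-1H-inden-1-one, via C1 hydroperoxide 25 (not isolated)
Conditions: benzyltrimethylammonium hydroxide (0.2 equiv, 40% in MeOH), pyridine, O2 (1 atm), 0 °C to rt
Reagents that add atoms: dioxygen, O=O
Why: Base-mediated autoxidation of an active methylene group, in which the catalytic hydroxide deprotonates only the indene CH2 (the most acidic CH), the indenyl anion should capture O2 at the unsubstituted and less hindered C1 to give hydroperoxide 25, and base-induced loss of water from this secondary hydroperoxide gives the indenone, a conversion known for fluorenes and 2,3-disubstituted indenes.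

Step 12
Reactants: 26 4-(1,3-dioxolan-2-yl)-2-(guaiazulen-3-yl)-3,7-dimethyl-1H-inden-1-one
Product: 27 2-(guaiazulen-3-yl)-3,7-dimethyl-1-oxo-1H-indene-4-carbaldehyde (CNP0233877.0)
Conditions: PPTS, acetone/H2O, 45 °C
Reagents that add atoms: water, O
Why: Mild acid-catalysed hydrolysis of the dioxolane frees the aldehyde, and the weak acid avoids protonation of the azulene while the fully substituted indenone is stable to it.

**Compound list**

1 | 4-bromotoluene | Cc1ccc(Br)cc1 | starting material
2 | (E)-but-2-enoyl chloride | C/C=C/C(Cl)=O | starting material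
3 | (E)-1-(5-bromo-2-methylphenyl)but-2-en-1-one | C/C=C/C(=O)c1cc(Br)ccc1C | intermediate
4 | 4-bromo-3,7-dimethyl-2,3-dihydro-1H-inden-1-one (racemic) | CC1CC(=O)c2c(C)ccc(Br)c21 | intermediate
5 | 3,7-dimethyl-1-oxo-2,3-dihydro-1H-indene-4-carbaldehyde (racemic) | CC1CC(=O)c2c(C)ccc(C=O)c21 | intermediate
6 | 4-(1,3-dioxolan-2-yl)-3,7-dimethyl-2,3-dihydro-1H-inden-1-one (racemic) | CC1CC(=O)c2c(C)ccc(C3OCCO3)c21 | intermediate
7 | {[7-(1,3-dioxolan-2-yl)-1,4-dimethyl-1H-inden-3-yl]oxy}trimethylsilane (racemic) | CC1C=C(O[Si](C)(C)C)c2c(C)ccc(C3OCCO3)c21 | intermediate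
8 | 2-bromo-4-(1,3-dioxolan-2-yl)-3,7-dimethyl-2,3-dihydro-1H-inden-1-one (diastereomer mixture) | CC1C(Br)C(=O)c2c(C)ccc(C3OCCO3)c21 | intermediate
9 | 2-bromo-4-(1,3-dioxolan-2-yl)-3,7-dimethyl-2,3-dihydro-1H-inden-1-ol (diastereomer mixture) | CC1C(Br)C(O)c2c(C)ccc(C3OCCO3)c21 | intermediate
10 | 2-(2-bromo-1,4-dimethyl-1H-inden-7-yl)-1,3-dioxolane (racemic) | CC1C(Br)=Cc2c(C)ccc(C3OCCO3)c21 | intermediate
11 | 2-(2-bromo-3,7-dimethyl-1H-inden-4-yl)-1,3-dioxolane | CC1=C(Br)Cc2c(C)ccc(C3OCCO3)c21 | intermediate
12 | 3-methylcyclopent-2-en-1-one | CC1=CC(=O)CC1 | starting material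
13 | [4-(1,3-dioxolan-2-yl)-3,7-dimethyl-1H-inden-2-yl]magnesium bromide | CC1=C([Mg]Br)Cc2c(C)ccc(C3OCCO3)c21 | intermediate
14 | 1-[4-(1,3-dioxolan-2-yl)-3,7-dimethyl-1H-inden-2-yl]-3-methylcyclopent-2-en-1-ol (racemic) | CC1=CC(O)(CC1)C1=C(C)c2c(C3OCCO3)ccc(C)c2C1 | intermediate
15 | 2-[3,7-dimethyl-2-(4-methylcyclopenta-1,3-dien-1-yl)-1H-inden-4-yl]-1,3-dioxolane | CC1=CC(=CC1)C1=C(C)c2c(C3OCCO3)ccc(C)c2C1 | intermediate
16 | 5-bromo-2-methylpyridine | Cc1ccc(Br)cn1 | starting material
17 | 5-isopropyl-2-methylpyridine | Cc1ccc(C(C)C)cn1 | intermediate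
18 | 1-bromobutane | CCCCBr | starting material
19 | 1-butyl-5-isopropyl-2-methylpyridinium bromide | [Br-].CCCC[n+]1cc(C(C)C)ccc1C | intermediate
20 | sodium 3-[4-(1,3-dioxolan-2-yl)-3,7-dimethyl-1H-inden-2-yl]-1-methylcyclopentadienide | [Na+].CC1=CC(=C[CH-]1)C1=C(C)c2c(C3OCCO3)ccc(C)c2C1 | intermediate
21 | 1-butyl-2-{4-[4-(1,3-dioxolan-2-yl)-3,7-dimethyl-1H-inden-2-yl]-2-methylcyclopenta-2,4-dien-1-yl}-3-isopropyl-6-methyl-1,2-dihydropyridine (diastereomer mixture) | CCCCN1C(C)=CC=C(C(C)C)C1C1C(C)=CC(=C1)C1=C(C)c2c(C3OCCO3)ccc(C)c2C1 | intermediate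
22 | N-butyl-5-({4-[4-(1,3-dioxolan-2-yl)-3,7-dimethyl-1H-inden-2-yl]-2-methylcyclopenta-2,4-dien-1-ylidene}methyl)-6-methylhepta-2,4-dien-2-amine (double-bond geometry not defined) | CCCCNC(C)=CC=C(C(C)C)C=C1C(C)=CC(=C1)C1=C(C)c2c(C3OCCO3)ccc(C)c2C1 | intermediate
23 | N-butyl-3-[4-(1,3-dioxolan-2-yl)-3,7-dimethyl-1H-inden-2-yl]-7-isopropyl-1,4-dimethyl-3a,4-dihydroazulen-4-amine (diastereomer mixture) | CCCCNC1(C)C=CC(C(C)C)=CC2=C(C)C=C(C21)C1=C(C)c2c(C3OCCO3)ccc(C)c2C1 | intermediate
24 | 2-[2-(7-isopropyl-1,4-dimethylazulen-3-yl)-3,7-dimethyl-1H-inden-4-yl]-1,3-dioxolane | CC1=C(c2cc(C)c3cc(C(C)C)ccc(C)c2-3)Cc2c(C)ccc(C3OCCO3)c21 | intermediate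
25 | 2-[1-hydroperoxy-2-(7-isopropyl-1,4-dimethylazulen-3-yl)-3,7-dimethyl-1H-inden-4-yl]-1,3-dioxolane (racemic) | CC1=C(c2cc(C)c3cc(C(C)C)ccc(C)c2-3)C(OO)c2c(C)ccc(C3OCCO3)c21 | intermediate
26 | 4-(1,3-dioxolan-2-yl)-2-(7-isopropyl-1,4-dimethylazulen-3-yl)-3,7-dimethyl-1H-inden-1-one | CC1=C(c2cc(C)c3cc(C(C)C)ccc(C)c2-3)C(=O)c2c(C)ccc(C3OCCO3)c21 | intermediate
27 | 2-(7-isopropyl-1,4-dimethylazulen-3-yl)-3,7-dimethyl-1-oxo-1H-indene-4-carbaldehyde | CC1=C(c2cc(C)c3cc(C(C)C)ccc(C)c2-3)C(=O)c2c(C)ccc(C=O)c21 | target

**Step count**

Total: 12 steps. Longest linear sequence: 10 steps (steps 1–7 and 10–12); steps 8 and 9 form the pyridinium branch.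

**Steps most likely to fail, with fallbacks**

Step 10. The cyclopentadienide may add through the CH next to the indenyl group or at C4 of the pyridinium ring. The ten-electron closure, which must form a bond to a fully substituted enamine carbon beside the bulky indenyl group, may also be slower than decomposition of the aminofulvene at the temperature needed. In that case the azulene would be bought and not built. The fallback sets out from 11 and rejoins the route at 24. Guaiazulene (commercial, Cc1ccc2c1cc(C(C)C)ccc2C) would be brominated at C3 with NBS in hexane at –20 °C to 3-bromo-7-isopropyl-1,4-dimethylazulene F1, which is used at once because it does not keep. The Grignard reagent 13, made from 11 as in step 7, would be transmetalated with ZnCl2 to [4-(1,3-dioxolan-2-yl)-3,7-dimethyl-1H-inden-2-yl]zinc chloride F2. Negishi coupling of F1 and F2 with Pd2(dba)3 and SPhos in THF at 40 °C should give 24 directly.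

Step 11. Oxygen may be captured at the methyl-bearing terminus of the indenyl anion and give a tertiary hydroperoxide that cannot become a ketone, or the base and oxygen may attack the acidic and oxidisable methyl groups of the azulene. The fallback sets out from 24 and comes back at the target 27. Compound 24 would be condensed with N,N-dimethyl-4-nitrosoaniline (CN(C)c1ccc(N=O)cc1; piperidine, EtOH, rt; Ehrlich–Sachs condensation). This reaction needs both hydrogens of the CH2 group and can therefore end only at C1. It should give N-[4-(dimethylamino)phenyl]-4-(1,3-dioxolan-2-yl)-2-(7-isopropyl-1,4-dimethylazulen-3-yl)-3,7-dimethyl-1H-inden-1-imine F3. Aqueous oxalic acid in THF would then hydrolyse the anil and the dioxolane together, so that step 12 is no longer needed.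

Step 7. The indenylmagnesium species may be quenched by the acidic CH2 of unreacted bromide, the hindered alkenyl nucleophile may enolise the enone instead of adding to it, or the diene may dimerise by Diels–Alder reaction on concentration. The fallback sets out from 11 and comes back at 15, forming the carbon–carbon bond by cross-coupling and not by carbonyl addition. Suzuki–Miyaura coupling of 11 with commercial 3-(4,4,5,5-tetramethyl-1,3,2-dioxaborolan-2-yl)cyclopent-2-en-1-one (CC1(C)OB(OC1(C)C)C1=CC(=O)CC1; PdCl2(dppf), K3PO4, dioxane/H2O, 80 °C) should give 3-[4-(1,3-dioxolan-2-yl)-3,7-dimethyl-1H-inden-2-yl]cyclopent-2-en-1-one F4. 1,2-Addition of the small nucleophile MeMgBr in the presence of CeCl3 (THF, –78 °C) would give 3-[4-(1,3-dioxolan-2-yl)-3,7-dimethyl-1H-inden-2-yl]-1-methylcyclopent-2-en-1-ol F5. Dehydration with PPTS and MgSO4 in CH2Cl2 would give 15 as a cyclopentadiene tautomer that leads to the same anion 20.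

**Further compounds**

F1 | step 10 | 3-bromo-7-isopropyl-1,4-dimethylazulene | Brc1cc(C)c2cc(C(C)C)ccc(C)c1-2
F2 | step 10 | [4-(1,3-dioxolan-2-yl)-3,7-dimethyl-1H-inden-2-yl]zinc chloride | CC1=C([Zn]Cl)Cc2c(C)ccc(C3OCCO3)c21
F3 | step 11 | N-[4-(dimethylamino)phenyl]-4-(1,3-dioxolan-2-yl)-2-(7-isopropyl-1,4-dimethylazulen-3-yl)-3,7-dimethyl-1H-inden-1-imine | CC1=C(c2cc(C)c3cc(C(C)C)ccc(C)c2-3)C(=Nc2ccc(N(C)C)cc2)c2c(C)ccc(C3OCCO3)c21
F4 | step 7 | 3-[4-(1,3-dioxolan-2-yl)-3,7-dimethyl-1H-inden-2-yl]cyclopent-2-en-1-one | O=C1CCC(=C1)C1=C(C)c2c(C3OCCO3)ccc(C)c2C1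
F5 | step 7 | 3-[4-(1,3-dioxolan-2-yl)-3,7-dimethyl-1H-inden-2-yl]-1-methylcyclopent-2-en-1-ol (racemic) | CC1(O)CCC(=C1)C1=C(C)c2c(C3OCCO3)ccc(C)c2C1
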